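**Two runs.** The north-east run held ten times the second nucleophile of the west run, yet after 25.0 min target and other capture product together stood at 44.3% there and 46.0% in the west run. So I took both products to come from one shared intermediate.

| flask | starting material | first nucleophile | second nucleophile | protic impurity | remark | time |
|---|---|---|---|---|---|---|
| west | 1 M | 0.50 equiv | 0.28 equiv (in portions, 2) | 0.050 M | run made earlier; portions every 25 min |  |
| north-east | 1 M | 0.50 equiv | 2.5 equiv (in portions, 2) | 0.050 M | run made earlier; portions every 25 min |  |
| ash | 1.0 M | 0.500 equiv | 0.250 equiv (in portions, 2) | 0.0500 M | the portions of second nucleophile follow each other after 25 min, the first at the start | 50 min |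
| larch | 1.0 M | 0.500 equiv | 0.500 equiv (in portions, 2) | 0.0500 M | the portions of second nucleophile follow each other after 25 min, the first at the start | 50 min |
| alder | 1.0 M | 0.500 equiv | 1.00 equiv (in portions, 2) | 0.0500 M | the portions of second nucleophile follow each other after 25 min, the first at the start | 50 min |
| oak | 1.0 M | 0.500 equiv | 2.00 equiv (in portions, 2) | 0.0500 M | the portions of second nucleophile follow each other after 25 min, the first at the start | 50 min |

| run | time / min | target / % | other capture product / % |
|---|---|---|---|
| west | 4.00 | 8.5 | 1.0 |
| west | 8.00 | 17.9 | 2.0 |
| west | 12.0 | 26.1 | 0 |
| west | 15.0 | 31.4 | 0.6 |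
| west | 20.0 | 37.9 | 0.5 |
| west | 25.0 | 44.4 | 1.6 |
| north-east | 1.50 | 2.4 | 0 |
| north-east | 5.00 | 10.0 | 0 |
| north-east | 8.00 | 14.6 | 0.6 |
| north-east | 15.0 | 29.7 | 2.2 |
| north-east | 20.0 | 36.6 | 4.4 |
| north-east | 25.0 | 39.0 | 5.3 |

(each reading ± 1 percentage point)

- the analysis behind the earlier runs scatters by 1 percentage point, standard deviation
- "hardly changes" means that all values lie within two and a half points (for a concentration: within two and a half percent of the largest)

1. share of target in all that became target or other capture product for ash, larch, alder, oak, in this order
2. how the row runs (hardly changes / falls all the way / rises all the way / falls, then rises / rises, then falls)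

**Two rates.** I assumed that target formed at a rate proportional to c(first nucleophile) and other capture product at a rate proportional to c(second nucleophile), each multiplied by the same c(intermediate). Dividing one rate by the other removes c(intermediate) and time. Summed over one portion, with c(second nucleophile) taken as constant, this gives: other capture product = c(second nucleophile) · ln(first nucleophile charged / first nucleophile left) / s.

In the north-east run, the portion was 1.25 M, and target 39.0% with other capture product 5.3%, counting first nucleophile left as its charge minus target, gave the reading s = 35.7, with a scatter of 1 percentage point on each reading. I called s the capture ratio, a selectivity factor: the rate of capture of the intermediate by first nucleophile divided by that by second nucleophile at equal concentration.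

**My expectation.** The two rates are equal when c(first nucleophile) = c(second nucleophile) / s. With both portions in, that meant c(first nucleophile) = 0.00700 M in ash and 0.0560 M in oak, a higher level in oak than in ash, so I expected the share to fall along the row.

**The forecast.** The forecast gave 72%, 72%, 72% and 71.3%, shape "hardly changes": “Share is therefore about 72% throughout”. Here it differed from my expectation.

**The result.** The row ran 91.1%, 85.9%, 80.0%, 74.8%; its shape: falls all the way.

    starting material ⇌ intermediate (K = 0.240, k = 4.60 × 10⁻⁴ s⁻¹)
    first nucleophile + intermediate → target (k = 0.130 M⁻¹ s⁻¹)
    second nucleophile + intermediate → other capture product (k = 0.00280 M⁻¹ s⁻¹)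
    starting material + protic impurity → quenched substrate (k = 8.70 × 10⁻⁴ M⁻¹ s⁻¹)

**What ran.** Up to 25.0 min, with one portion in and 12.3% of the first nucleophile left in ash and 16.8% in oak, the capture ratio put other capture product at 0.734% in ash and 5.00% in oak, against 0.552% and 3.77% in the flasks. By 50.0 min, with first nucleophile at 0% in ash, other capture product had reached 4.86% in ash and 16.7% in oak, while ash still held 34.9% starting material and 6.35% intermediate.

The earlier runs and the new flask were generated by integration from invented constants.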